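**Plan**

- The retrosynthesis first cuts the ester between C7 of unit A and O1 of unit B, then the two caffeoyl esters at O5. Both rings are then the same protected ent-quinate (quinate numbering: C1 quaternary carbinol carrying carboxyl C7, cis-diol at C3/C4, acylated C5).
- In that ring the bonds C3–C4 and C4–C5 are cut (double Henry transform, C4 = nitromethane carbon). What is left, C3–C2–C1(O1)(C7)–C6–C5 with oxidised ends, is citric acid, with O1 and C7 tied as a methylene dioxolanone.
- Forward: citric acid → dioxolanone dialdehyde → nitromethane closes the only carbocycle → Nef reaction, hydride, acetonide, allyl ester, 5-O-caffeoylation → monomer 19. Monomer 19 serves as the acceptor and, after O1 silylation and deallylation, as the donor → union → deprotection.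
- Stereochemistry: C3 and C5 (both S, as in both rings of the target) come from the chiral Cu(OAc)2–bis(oxazoline) catalyst. C4 comes from axial hydride addition to the ketone, which also makes C1 stereogenic (C1 is no stereocentre while C4 is trigonal). The E-alkenes come from caffeic acid.

Key step: step 4

Assumption: the Cu(OAc)2/bis(oxazoline) catalyst is taken to show the same sense of induction here as with simple aliphatic aldehydes; the ligand enantiomer that gives (S)-nitro alcohols is used, and its antipode if the (3R,5R) series should result.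

In the names, "ent-quinic acid" means (1R,3S,4R,5S)-1,3,4,5-tetrahydroxycyclohexane-1-carboxylic acid, with quinate numbering.

**Route**

Step 1
Reactants: 1 citric acid; 2 paraformaldehyde (formaldehyde source)
Product: 3 2,2'-(5-oxo-1,3-dioxolane-4,4-diyl)diacetic acid
Conditions: (CH2O)n, neat melt, 140–150 °C; recrystallisation from water
Reagents that add atoms: none
Why: The α-hydroxy acid unit of citric acid condenses with formaldehyde to the five-membered 1,3-dioxolan-4-one (acetalisation with lactonisation), a long-known derivative that masks O1 and C7 and leaves the two acetic acid arms free.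

Step 2
Reactants: 3 dioxolanone diacid
Product: 4 5,5-bis(2-hydroxyethyl)-1,3-dioxolan-4-one
Conditions: BH3·THF (2.5 equiv), THF, 0 °C → rt; MeOH quench; used crude
Reagents that add atoms: none
Why: Borane reduces free carboxylic acids through acyloxyboranes far faster than it attacks the electron-poor dioxolanone carbonyl (chemoselective borane reduction), as known for the dioxolanones of malic acid.

Step 3
Reactants: 4 diol
Product: 5 2,2'-(5-oxo-1,3-dioxolane-4,4-diyl)diacetaldehyde
Conditions: DMP [1,1,1-triacetoxy-1,1-dihydro-1,2-benziodoxol-3(1H)-one] (2.4 equiv), CH2Cl2, 0 °C → rt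
Reagents that add atoms: none
Why: Periodinane oxidation of primary alcohols to aldehydes runs under nearly neutral, water-free conditions, which spare the acylal and avoid base-induced β-elimination of O1 from the β-oxy aldehyde.

Step 4
Reactants: 5 dialdehyde; 6 nitromethane
Product: 8 (7S,9S)-7,9-dihydroxy-8-nitro-1,3-dioxaspiro[4.5]decan-4-one [quinate numbering: (3S,5S)-trans-diol; nitro at C4 cis to 3-OH; O1 cis to 3-OH], via mono-adduct aldehyde 7 (not isolated)
Conditions: CH3NO2 (1.1 equiv), Cu(OAc)2·H2O (10 mol %), chiral 2,2'-(propane-2,2-diyl)bis(indeno-oxazoline) ligand (11 mol %), i-PrOH, −20 °C, moderate dilution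
Reagents that add atoms: none
Why: Proposed new method: the acetate of the chiral Cu(OAc)2–bis(oxazoline) complex deprotonates nitromethane bound to that complex, the nitronate adds to an aldehyde held on the same divalent copper centre, and the β-hydroxy nitroalkane 7, more acidic than nitromethane, is deprotonated again and adds through C4 to the second aldehyde; the closest known reactions are the base-mediated dialdehyde–nitromethane cyclisation to nitrocyclohexanediols and the Cu(OAc)2/bis(oxazoline)-catalysed enantioselective intermolecular Henry reaction of aliphatic aldehydes. The ring closes in a 6-(enolexo)-exo-trig mode, helped by the gem-disubstituent effect of quaternary C1. C3 and C5 are both set by the catalyst, which has to present the same aldehyde face in the intermolecular and in the intramolecular addition, so that both carbinols are S and it does not matter which of the two enantiotopic arms of the achiral dialdehyde reacts first; C4 is epimerisable and should settle with nitro equatorial, and C1 is stereogenic only through C4, so both are defined for good at the ketone stage. The step needs ring closure to win over a second intermolecular addition, which near-stoichiometric nitromethane and the higher acidity of 7 should secure, and it needs the kinetic trans-(S,S) diol to survive against retro-Henry equilibration to the all-equatorial cis (meso) diol, which the weakly basic acetate catalyst at low temperature should allow. The acetal-type O1 is a poor leaving group, so β-elimination from the β-oxy aldehydes is not expected under these nearly neutral conditions.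

Step 5
Reactants: 8 nitro diol
Product: 9 3,5-bis-O-triethylsilyl ether of 8
Conditions: Et3SiOTf (2.4 equiv), 2,6-lutidine, CH2Cl2, −78 → −20 °C
Reagents that add atoms: triethylsilyl triflate, CC[Si](CC)(CC)OS(=O)(=O)C(F)(F)F
Why: A silyl triflate with a hindered pyridine base silylates both secondary alcohols (O-silylation) without forming an alkoxide, so the retro-Henry pathway stays closed here and in the basic step that follows.

Step 6
Reactants: 9 bis-silyl nitro compound
Product: 11 (7S,9S)-7,9-bis(triethylsilyloxy)-1,3-dioxaspiro[4.5]decane-4,8-dione (C4 ketone), via potassium nitronate 10 (not isolated)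
Conditions: KOt-Bu (1.05 equiv), THF, −78 °C; then dimethyldioxirane in acetone, −78 → −20 °C; pH 7 buffer
Reagents that add atoms: dimethyldioxirane, CC1(C)OO1
Why: Deprotonation gives the nitronate, whose C=N bond is oxidised by the dioxirane to the ketone with loss of nitrite (oxidative Nef reaction); the silyl ethers block retro-Henry cleavage, a silanolate is too poor a leaving group for β-elimination at low temperature, and any C4 epimer of 9 converges on the same ketone.

Step 7
Reactants: 11 ketone
Product: 12 3,5-bis-O-triethylsilyl-ent-quinic acid 1,7-methylene acetal-lactone (4-OH cis to O3 and O1, trans to O5)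
Conditions: NaBH4, THF/EtOH (4:1), −78 → −40 °C
Reagents that add atoms: none
Why: Hydride should add along the axial trajectory of the chair that has ring oxygen O1 and the 3-silyloxy group axial and acyl carbon C7 equatorial, anti to the axial C3–O bond (substrate-controlled borohydride reduction of an α-oxy cyclohexanone), which places the new 4-OH equatorial, cis to O3 and O1, as in ent-quinic acid.

Step 8
Reactants: 12 bis-silyl alcohol
Product: 14 3,4-O-isopropylidene-ent-quinic acid 1,7-methylene acetal-lactone (5-OH free), via triol 13 (not isolated)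
Conditions: TsOH·H2O (cat.), acetone/2,2-dimethoxypropane (4:1), rt
Reagents that add atoms: 2,2-dimethoxypropane, COC(C)(C)OC
Why: Acid cleaves the two triethylsilyl ethers and the cis-3,4-diol is captured as the five-membered isopropylidene acetal (transacetalisation), a trans-fused acetal across O4/O5 being strained, so only the 5-OH stays free, as in the known bis-acetonide of quinic acid.

Step 9
Reactants: 14 acetonide dioxolanone
Product: 15 allyl 3,4-O-isopropylidene-ent-quinate (1-OH and 5-OH free)
Conditions: allyl alcohol (solvent), K2CO3 (cat.), 0 °C → rt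
Reagents that add atoms: allyl alcohol, C=CCO
Why: The dioxolanone is an activated acylal-type lactone that undergoes base-catalysed transesterification with allyl alcohol, the hemiacetal alkoxide released at O1 losing formaldehyde, and in neat alcohol the strained bicyclic lactone to O5 stays open.

Step 10
Reactants: 16 caffeic acid
Product: 18 (E)-3-[3,4-bis(methoxymethoxy)phenyl]acrylic acid, via methoxymethyl ester 17 (not isolated)
Conditions: MeOCH2Cl (3.5 equiv), i-Pr2NEt, CH2Cl2, 0 °C → rt; then LiOH, THF/H2O, rt; HCl to pH 3–4 at 0 °C
Reagents that add atoms: chloromethyl methyl ether, COCCl; lithium hydroxide, [Li+].[OH-]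
Why: Chloromethyl methyl ether alkylates both phenols and the carboxylate (Williamson-type O-alkylation), and mild saponification then removes only the methoxymethyl ester.

Step 11
Reactants: 15 diol ester; 18 protected caffeic acid
Product: 19 allyl 5-O-[(E)-3,4-bis(methoxymethoxy)cinnamoyl]-3,4-O-isopropylidene-ent-quinate (1-OH free)
Conditions: EDC·HCl, DMAP, CH2Cl2, 0 °C → rt
Reagents that add atoms: none
Why: Carbodiimide/DMAP acylation (Steglich esterification) takes place at the secondary 5-OH, the tertiary 1-OH next to the ester being too hindered, as in the established acylation of 3,4-O-isopropylidene quinates.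

Step 12
Reactants: 19 monomer (first portion)
Product: 20 1-O-triethylsilyl ether of 19
Conditions: Et3SiCl (2 equiv), imidazole (3 equiv), DMAP (0.2 equiv), DMF, rt → 40 °C
Reagents that add atoms: triethylsilyl chloride, CC[Si](CC)(CC)Cl
Why: Imidazole-promoted silylation with the chlorosilane through the N-silylimidazolium species, assisted by DMAP (O-silylation), reaches the tertiary 1-OH because the triethylsilyl group is small, and it needs neither a silyl triflate, which would attack the methoxymethyl ethers, nor a strong base, which could start transesterification.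

Step 13
Reactants: 20 silylated allyl ester
Product: 21 5-O-[(E)-3,4-bis(methoxymethoxy)cinnamoyl]-3,4-O-isopropylidene-1-O-triethylsilyl-ent-quinic acid
Conditions: Pd(PPh3)4 (5 mol %), morpholine (1.5 equiv), THF, rt; pH 5 buffer wash
Reagents that add atoms: none
Why: Zerovalent palladium ionises the allyl ester to a π-allyl complex that morpholine intercepts (Tsuji–Trost deallylation), leaving silyl ether, acetals and cinnamate untouched.

Step 14
Reactants: 21 donor acid; 19 monomer (second portion, acceptor)
Product: 24 fully protected dimer [C7 of the 1-O-silyl unit A esterified to O1 of allyl ester unit B], via acid chloride 22 (not isolated), via lithium alkoxide 23 (not isolated)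
Conditions: 21, 1-chloro-N,N,2-trimethylprop-1-en-1-amine, CH2Cl2, 0 °C → rt; separately 19, LiN(SiMe3)2, THF, −78 °C; combine, −78 → 0 °C
Reagents that add atoms: none
Why: The α-chloroenamine converts the acid into its chloride under neutral conditions and a preformed lithium tertiary alkoxide is the classical partner for hindered acid chlorides (alkoxide acylation), the O1 silyl ether of the donor preventing self-condensation and the trans arrangement of O1 and the 5-O-acyl group in the acceptor excluding acyl migration.

Step 15
Reactants: 24 protected dimer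
Product: 25 protected dimer with free carboxylic acid on unit B
Conditions: Pd(PPh3)4 (5 mol %), morpholine (1.5 equiv), THF, rt
Reagents that add atoms: none
Why: The only allyl group left is removed through the π-allyl palladium complex (Tsuji–Trost deallylation), a method that does not touch the three other esters.

Step 16
Reactants: 25 acid
Product: 26 target CNP0107948.2
Conditions: TFA/H2O (9:1), 0 °C → rt; reversed-phase chromatography
Reagents that add atoms: none
Why: Aqueous trifluoroacetic acid hydrolyses the two isopropylidene acetals, the four aryl methoxymethyl ethers and the tertiary silyl ether (acid-catalysed acetal and silyl ether cleavage), while the esters should persist because ionisation of the tertiary C1–O bond would place a cation next to a carboxyl group.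

**Compound list**

1 | citric acid | OC(=O)CC(O)(CC(=O)O)C(=O)O | starting material
2 | paraformaldehyde (as formaldehyde) | C=O | starting material
3 | 2,2'-(5-oxo-1,3-dioxolane-4,4-diyl)diacetic acid | OC(=O)CC1(CC(=O)O)OCOC1=O | intermediate
4 | 5,5-bis(2-hydroxyethyl)-1,3-dioxolan-4-one | OCCC1(CCO)OCOC1=O | intermediate
5 | 2,2'-(5-oxo-1,3-dioxolane-4,4-diyl)diacetaldehyde | O=CCC1(CC=O)OCOC1=O | intermediate
6 | nitromethane | C[N+](=O)[O-] | starting material
7 | 2-{4-[(2S)-2-hydroxy-3-nitropropyl]-5-oxo-1,3-dioxolan-4-yl}acetaldehyde (either configuration at the ring carbon) | O=CCC1(C[C@H](O)C[N+](=O)[O-])OCOC1=O | intermediate (not isolated)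
8 | (7S,9S)-7,9-dihydroxy-8-nitro-1,3-dioxaspiro[4.5]decan-4-one; nitro cis to 3-OH, O1 cis to 3-OH (quinate numbering) | O[C@H]1C[C@@](O2)(C(=O)OC2)C[C@H](O)[C@@H]1[N+](=O)[O-] | intermediate
9 | 3,5-bis-O-triethylsilyl ether of 8 | CC[Si](CC)(CC)O[C@H]1C[C@@](O2)(C(=O)OC2)C[C@H](O[Si](CC)(CC)CC)[C@@H]1[N+](=O)[O-] | intermediate
10 | potassium nitronate of 9 | CC[Si](CC)(CC)O[C@H]1CC2(OCOC2=O)C[C@H](O[Si](CC)(CC)CC)C1=[N+]([O-])[O-].[K+] | intermediate (not isolated)
11 | (7S,9S)-7,9-bis(triethylsilyloxy)-1,3-dioxaspiro[4.5]decane-4,8-dione | CC[Si](CC)(CC)O[C@H]1CC2(OCOC2=O)C[C@H](O[Si](CC)(CC)CC)C1=O | intermediate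
12 | 3,5-bis-O-triethylsilyl-ent-quinic acid 1,7-methylene acetal-lactone | CC[Si](CC)(CC)O[C@H]1C[C@@](O2)(C(=O)OC2)C[C@H](O[Si](CC)(CC)CC)[C@@H]1O | intermediate
13 | ent-quinic acid 1,7-methylene acetal-lactone (3,4,5-triol) | O[C@H]1C[C@@](O2)(C(=O)OC2)C[C@H](O)[C@@H]1O | intermediate (not isolated)
14 | 3,4-O-isopropylidene-ent-quinic acid 1,7-methylene acetal-lactone | O[C@H]1C[C@@](O2)(C(=O)OC2)C[C@H](O3)[C@@H]1OC3(C)C | intermediate
15 | allyl 3,4-O-isopropylidene-ent-quinate | O[C@H]1C[C@@](O)(C(=O)OCC=C)C[C@H](O2)[C@@H]1OC2(C)C | intermediate
16 | caffeic acid | O=C(O)/C=C/c1ccc(O)c(O)c1 | starting material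
17 | methoxymethyl (E)-3-[3,4-bis(methoxymethoxy)phenyl]acrylate | COCOC(=O)/C=C/c1ccc(OCOC)c(OCOC)c1 | intermediate (not isolated)
18 | (E)-3-[3,4-bis(methoxymethoxy)phenyl]acrylic acid | OC(=O)/C=C/c1ccc(OCOC)c(OCOC)c1 | intermediate
19 | allyl 5-O-[(E)-3,4-bis(methoxymethoxy)cinnamoyl]-3,4-O-isopropylidene-ent-quinate | COCOc1ccc(/C=C/C(=O)O[C@H]2C[C@@](O)(C(=O)OCC=C)C[C@H](O3)[C@@H]2OC3(C)C)cc1OCOC | intermediate
20 | 1-O-triethylsilyl ether of 19 | COCOc1ccc(/C=C/C(=O)O[C@H]2C[C@@](O[Si](CC)(CC)CC)(C(=O)OCC=C)C[C@H](O3)[C@@H]2OC3(C)C)cc1OCOC | intermediate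
21 | 5-O-[(E)-3,4-bis(methoxymethoxy)cinnamoyl]-3,4-O-isopropylidene-1-O-triethylsilyl-ent-quinic acid | COCOc1ccc(/C=C/C(=O)O[C@H]2C[C@@](O[Si](CC)(CC)CC)(C(=O)O)C[C@H](O3)[C@@H]2OC3(C)C)cc1OCOC | intermediate
22 | acid chloride of 21 | COCOc1ccc(/C=C/C(=O)O[C@H]2C[C@@](O[Si](CC)(CC)CC)(C(=O)Cl)C[C@H](O3)[C@@H]2OC3(C)C)cc1OCOC | intermediate (not isolated)
23 | lithium 1-alkoxide of 19 | COCOc1ccc(/C=C/C(=O)O[C@H]2C[C@@]([O-])(C(=O)OCC=C)C[C@H](O3)[C@@H]2OC3(C)C)cc1OCOC.[Li+] | intermediate (not isolated)
24 | protected dimer: unit A (1-O-triethylsilyl, 3,4-O-isopropylidene, 5-O-protected caffeoyl) acylating O1 of unit B (allyl ester, 3,4-O-isopropylidene, 5-O-protected caffeoyl) | COCOc1ccc(/C=C/C(=O)O[C@H]2C[C@@](O[Si](CC)(CC)CC)(C(=O)O[C@@]4(C(=O)OCC=C)C[C@H](OC(=O)/C=C/c5ccc(OCOC)c(OCOC)c5)[C@@H](O6)[C@@H](OC6(C)C)C4)C[C@H](O3)[C@@H]2OC3(C)C)cc1OCOC | intermediate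
25 | protected dimer, unit B as free acid | COCOc1ccc(/C=C/C(=O)O[C@H]2C[C@@](O[Si](CC)(CC)CC)(C(=O)O[C@@]4(C(=O)O)C[C@H](OC(=O)/C=C/c5ccc(OCOC)c(OCOC)c5)[C@@H](O6)[C@@H](OC6(C)C)C4)C[C@H](O3)[C@@H]2OC3(C)C)cc1OCOC | intermediate
26 | CNP0107948.2: 5-O-caffeoyl-ent-quinic acid acylated at O1 by the carboxyl group of a second 5-O-caffeoyl-ent-quinic acid | O=C(/C=C/c1ccc(O)c(O)c1)O[C@H]1C[C@@](O)(C(=O)O[C@@]2(C(=O)O)C[C@H](OC(=O)/C=C/c3ccc(O)c(O)c3)[C@@H](O)[C@@H](O)C2)C[C@H](O)[C@@H]1O | target

**Step count**

Total: 16 steps. Longest linear sequence: 15 steps (steps 1–9 and 11–16; step 10 is the one-step side branch).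

**Steps most likely to fail**

1. Step 4 (proposed new method). What may go wrong is loss of kinetic control: retro-Henry equilibration towards the cis diol, weak face discrimination in the intramolecular addition, or a second intermolecular addition of nitromethane.
Fallback with known chemistry, setting out from 5 and 6 and rejoining at 8: the two are cyclised with a catalytic amine base (Et3N, THF, 0 °C), the long-known dialdehyde–nitromethane cyclisation. This gives the racemic trans diol, that is 8 together with its (3R,5R)-enantiomer F1, beside the cis (meso) nitro diol F2. F2 is the thermodynamic isomer; it is separated and returned to the basic medium, where it re-equilibrates by retro-Henry reaction, so much of the material has to be recycled. Lipase-catalysed acetylation of the racemate (immobilised Candida antarctica lipase B, vinyl acetate, MTBE, 30 °C) should, by the usual preference of lipases for (R)-configured ring carbinols, turn F1 into the (3R,5R)-diacetate F3 and leave 8 free. Chromatography returns the route to 8.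

2. Step 14. What may go wrong is that acylation of the flexible, hindered tertiary alkoxide by the equally hindered acid chloride stalls, so that transesterification or silyl transfer by the alkoxide takes over.
Fallback, setting out from 15 (with 22 and 18) and rejoining at 24: the acceptor is changed to the tied-back bridgehead alcohol for which 1-O-acylation is established. Diol ester 15 is lactonised (DBU cat., toluene, 80 °C, allyl alcohol distilled off) to 3,4-O-isopropylidene-ent-quinide F4, whose only free hydroxyl is O1. Its lithium alkoxide (LiN(SiMe3)2, THF, −78 °C) is acylated with acid chloride 22 to the 1-O-acyl lactone F5. The strained γ-lactone of F5 is reopened with allyl alcohol and a trace of K2CO3 at 0 °C to the 5-hydroxy allyl ester F6. Steglich esterification of F6 with acid 18 gives 24.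

3. Step 7. What may go wrong is poor facial selectivity, if the two chairs of the spiro ketone are populated and reduced at similar rates.
Fallback, setting out from 11 and rejoining at 15: the conformational control element is changed before the hydride step. The dioxolanone of 11 is opened with allyl alcohol (K2CO3 cat., 0 °C, short contact) to the allyl hydroxy ester ketone F7. In F7, as in quinic esters, the chair with equatorial ester and axial 1-OH hydrogen-bonded to the axial 3-oxygen should be strongly preferred. NaBH4 (THF/EtOH, −78 °C) then gives allyl 3,5-bis-O-triethylsilyl-ent-quinate F8, and the conditions of step 8 convert F8 into 15.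

**Further compounds**

F1 | step 4 | (7R,9R)-enantiomer of nitro diol 8 | O[C@@H]1C[C@](O2)(C(=O)OC2)C[C@@H](O)[C@H]1[N+](=O)[O-]
F2 | step 4 | cis (meso) 7,9-dihydroxy-8-nitro-1,3-dioxaspiro[4.5]decan-4-one, nitro trans to both hydroxyls, O1 trans to the hydroxyls (its C1 epimer may accompany it) | O[C@@H]1C[C@](O2)(C(=O)OC2)C[C@H](O)[C@H]1[N+](=O)[O-]
F3 | step 4 | 7,9-diacetate of F1 | CC(=O)O[C@@H]1C[C@](O2)(C(=O)OC2)C[C@@H](OC(C)=O)[C@H]1[N+](=O)[O-]
F4 | step 14 | 3,4-O-isopropylidene-ent-quinide (1,5-lactone, 1-OH free) | O[C@]1(C(=O)O2)C[C@H](O3)[C@H](OC3(C)C)[C@@H]2C1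
F5 | step 14 | 1-O-acyl derivative of F4 carrying the acyl group of 22 | COCOc1ccc(/C=C/C(=O)O[C@H]2C[C@@](O[Si](CC)(CC)CC)(C(=O)O[C@]4(C(=O)O7)C[C@H](O6)[C@H](OC6(C)C)[C@@H]7C4)C[C@H](O3)[C@@H]2OC3(C)C)cc1OCOC
F6 | step 14 | allyl ester of ring-opened F5 with free 5-OH on unit B | COCOc1ccc(/C=C/C(=O)O[C@H]2C[C@@](O[Si](CC)(CC)CC)(C(=O)O[C@@]4(C(=O)OCC=C)C[C@H](O)[C@@H](O6)[C@@H](OC6(C)C)C4)C[C@H](O3)[C@@H]2OC3(C)C)cc1OCOC
F7 | step 7 | allyl (3S,5S)-1-hydroxy-4-oxo-3,5-bis(triethylsilyloxy)cyclohexane-1-carboxylate | CC[Si](CC)(CC)O[C@H]1CC(O)(C(=O)OCC=C)C[C@H](O[Si](CC)(CC)CC)C1=O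
F8 | step 7 | allyl 3,5-bis-O-triethylsilyl-ent-quinate | CC[Si](CC)(CC)O[C@H]1C[C@@](O)(C(=O)OCC=C)C[C@H](O[Si](CC)(CC)CC)[C@@H]1O
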